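## Retrosynthetic overview
1. Lactol **14** comes from Pd(0) deallylation of **13**. Compound **13** comes from chemoselective oxidation of the primary alcohol in diol **12**; the aldehyde closes onto the benzylic Ca–OH, so the strained trans-fused lactol (ring 1) forms last.
2. THF ring 2 is closed by 5-exo Williamson etherification of a C-9 tosylate by the benzylic Ce alkoxide, after a lactone template is opened; Ce keeps its configuration.
3. Ca and Cd come from the aldol of the lithium enolate of cis-lactone **8** with aldehyde **4**, which sets Cd anti to the 4-substituent.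
4. Lactone **8** comes from an Evans Mg(II)-catalysed anti-aldol of succinimide **3** with **4**, then lactonisation, imide reduction and TBS protection. Ring order: lactone template, then THF ring 2, then lactol ring 1.

**Assumptions**
- The target SMILES is taken literally, including its trans ring fusion (Cc and Cd on opposite faces) and the drawn lactol anomer. Ca = C-7, Cd = C-8, Cc = C-8′, Ce = C-7′, Cb = the lactol carbon, C9 = the ring-2 CH2.
- The phenols are carried as allyl ethers, using commercial O-allylvanillin.

## Route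

**Step 1**
Reactants: 1 (monomethyl succinate); 2 ((R)-4-benzyl-1,3-oxazolidin-2-one)
Product: 3 ((4R)-4-benzyl-3-(4-methoxy-4-oxobutanoyl)-1,3-oxazolidin-2-one)
Conditions: PivCl, Et3N, THF, –20 → 0 °C; then Li salt of 2 (n-BuLi, THF, –78 → 0 °C)
Reagents that add atoms: none (the pivaloyl group and Li are lost)
Why: Mixed-anhydride N-acylation (Evans imide formation) attaches the auxiliary at the acid end of the succinate, and no stereocentre forms.

**Step 2**
Reactants: 3; 4 (4-(allyloxy)-3-methoxybenzaldehyde)
Product: 5 (methyl (3S,4R)-3-{[(4R)-4-benzyl-2-oxo-1,3-oxazolidin-3-yl]carbonyl}-4-[4-(allyloxy)-3-methoxyphenyl]-4-(trimethylsilyloxy)butanoate)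
Conditions: MgCl2 (10 mol %), Et3N (2 equiv), TMSCl (2 equiv), EtOAc, 23 °C
Reagents that add atoms: chlorotrimethylsilane, C[Si](C)(C)Cl (TMS stays on the aldol oxygen)
Why: In the Evans Mg(II)-catalysed anti-aldol, the chelated Z-enolate of the (R)-imide is attacked by the aldehyde on the face opposite the benzyl group, which sets Cc as S, and the anti-selective transition state sets Ce as R.

**Step 3**
Reactants: 5
Product: 6 ((4R)-4-benzyl-3-{[(4S,5R)-5-[4-(allyloxy)-3-methoxyphenyl]-2-oxooxolan-4-yl]carbonyl}-1,3-oxazolidin-2-one)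
Conditions: 1 M HCl, THF, 0 °C; then PPTS (20 mol %), toluene, 50 °C
Reagents that add atoms: none (TMS and MeOH are lost)
Why: Acid removes the TMS group and the free benzylic OH closes onto the methyl ester in a γ-lactonisation; the anti-aldol relationship makes the 4-acyl and 5-aryl groups cis, and no stereocentre is touched.

**Step 4**
Reactants: 6
Product: 7 ((4R,5R)-5-[4-(allyloxy)-3-methoxyphenyl]-4-(hydroxymethyl)oxolan-2-one); auxiliary 2 is recovered
Conditions: LiBH4 (1.5 equiv), THF, MeOH (1.1 equiv), 0 °C, 30 min; pH 7 buffer work-up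
Reagents that add atoms: none (hydride only)
Why: The N-acyl oxazolidinone is much more electrophilic than the hindered lactone, so hydride cleaves it reductively to the primary alcohol without changing Cc or Ce.

**Step 5**
Reactants: 7
Product: 8 ((4R,5R)-5-[4-(allyloxy)-3-methoxyphenyl]-4-{[(tert-butyldimethylsilyl)oxy]methyl}oxolan-2-one)
Conditions: TBSCl, imidazole, DMF, 0 °C
Reagents that add atoms: tert-butyldimethylsilyl chloride, CC(C)(C)[Si](C)(C)Cl (TBS stays on the primary oxygen)
Why: Silylation of the primary alcohol stops it translactonising onto the ring-2 lactone carbonyl and masks C-9′ (Cb) until the last stage.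

**Step 6**
Reactants: 8; 4
Product: 9 ((3R,4R,5R)-5-[4-(allyloxy)-3-methoxyphenyl]-3-[(S)-[4-(allyloxy)-3-methoxyphenyl](hydroxy)methyl]-4-{[(tert-butyldimethylsilyl)oxy]methyl}oxolan-2-one)
Conditions: LiHMDS (1.1 equiv), THF, –78 °C; then 4 (1.5 equiv), –78 °C, 1 h; NH4Cl quench at –78 °C
Reagents that add atoms: none (the aldehyde 4 is a listed reactant; only H comes from the quench)
Why: Lactone-enolate aldol: the 4-CH2OTBS and 5-aryl groups are cis and block one face, so the aldehyde adds to C-3 from the other face, giving the trans-3,4 relationship and fixing Cd, while the cyclic (E)-enolate chair transition state favours the anti carbinol, Ca = S; the diastereomers are separated by chromatography.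

**Step 7**
Reactants: 9
Product: 10 ((1S,2S,3R,4R)-1,4-bis[4-(allyloxy)-3-methoxyphenyl]-2-(hydroxymethyl)-3-{[(tert-butyldimethylsilyl)oxy]methyl}butane-1,4-diol)
Conditions: LiBH4 (4 equiv), THF, MeOH (cat.), 0 °C → rt
Reagents that add atoms: none (hydride only)
Why: Borohydride reduction of the lactone opens ring 2 to the C-9 primary alcohol and the free benzylic Ce–OH; no stereocentre is involved and the allyl ethers and TBS ether are inert.

**Step 8**
Reactants: 10
Product: 11 ((S)-[(2R,3R,4S)-2-[4-(allyloxy)-3-methoxyphenyl]-3-({[tert-butyldimethylsilyl]oxy}methyl)oxolan-4-yl][4-(allyloxy)-3-methoxyphenyl]methanol)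
Conditions: (i) TsCl (1.05 equiv), Et3N, Me3N·HCl (cat.), CH2Cl2, 0 °C; (ii) NaH (3 equiv), THF, 0 °C → rt
Reagents that add atoms: none (the tosyl group leaves as TsONa)
Why: Selective tosylation of the only primary OH followed by intramolecular Williamson etherification (5-exo-tet) by the Ce alkoxide closes ring 2 with retention at Ce and no change at Cc or Cd, giving the 2,3-cis-3,4-trans-trisubstituted THF; the Ca alkoxide cannot compete because it would form an oxetane.

**Step 9**
Reactants: 11
Product: 12 ((S)-[(2R,3R,4S)-2-[4-(allyloxy)-3-methoxyphenyl]-3-(hydroxymethyl)oxolan-4-yl][4-(allyloxy)-3-methoxyphenyl]methanol)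
Conditions: TBAF (1.2 equiv), THF, 0 °C
Reagents that add atoms: none
Why: Fluoride cleaves the primary TBS ether (silyl deprotection) without touching the ether rings, the allyl ethers or any stereocentre.

**Step 10**
Reactants: 12
Product: 13 ((1R,3S,3aS,6R,6aS)-3,6-bis[4-(allyloxy)-3-methoxyphenyl]hexahydrofuro[3,4-c]furan-1-ol)
Conditions: DMP (1.05 equiv), NaHCO3 (solid), CH2Cl2, 0 °C, 30 min
Reagents that add atoms: none (DMP acts only as oxidant and its atoms are lost)
Why: Proposed new method: the unhindered primary alcohol is oxidised faster than the hindered benzylic secondary alcohol, and the aldehyde is trapped at once by 5-exo hemiacetalisation onto Ca–OH. The trans-fused lactol survives because its new ring contains no sp2 atom, and buffering plus 0 °C prevent enolisation at Cc, which would epimerise it to the cis-fused isomer. The closest known reaction is oxidation of 1,4-diols to lactols, and the anomer drawn in the target is assumed to be the persisting one.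

**Step 11**
Reactants: 13
Product: 14 (the target: (1R,3S,3aS,6R,6aS)-3,6-bis(4-hydroxy-3-methoxyphenyl)hexahydrofuro[3,4-c]furan-1-ol)
Conditions: Pd(PPh3)4 (5 mol %), PhSiH3 (3 equiv), CH2Cl2, 23 °C
Reagents that add atoms: none (hydride only; propene is lost)
Why: Pd(0)-catalysed Tsuji–Trost deallylation with a silane scavenger removes both aryl allyl ethers under neutral conditions, leaving the lactol, the benzylic C–O bonds and all five stereocentres untouched.

## Compound list
| # | Name | SMILES | Role |
|---|---|---|---|
| 1 | Monomethyl succinate | COC(=O)CCC(=O)O | starting material |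
| 2 | (R)-4-Benzyl-1,3-oxazolidin-2-one | O=C1N[C@H](Cc2ccccc2)CO1 | starting material |
| 3 | (4R)-4-Benzyl-3-(4-methoxy-4-oxobutanoyl)oxazolidin-2-one | COC(=O)CCC(=O)N1[C@H](Cc2ccccc2)COC1=O | intermediate |
| 4 | 4-(Allyloxy)-3-methoxybenzaldehyde | C=CCOc1ccc(C=O)cc1OC | starting material |
| 5 | anti-Aldol TMS ether | COC(=O)C[C@H](C(=O)N1[C@H](Cc2ccccc2)COC1=O)[C@@H](O[Si](C)(C)C)c1ccc(OCC=C)c(OC)c1 | intermediate |
| 6 | cis-4,5-Lactone imide | C=CCOc1ccc(cc1OC)[C@@H]2OC(=O)C[C@@H]2C(=O)N3[C@H](Cc4ccccc4)COC3=O | intermediate |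
| 7 | cis-4-(Hydroxymethyl)-5-aryl lactone | C=CCOc1ccc(cc1OC)[C@@H]2OC(=O)C[C@@H]2CO | intermediate |
| 8 | cis-4-(TBSOCH2)-5-aryl lactone | C=CCOc1ccc(cc1OC)[C@@H]2OC(=O)C[C@@H]2CO[Si](C)(C)C(C)(C)C | intermediate |
| 9 | Lactone aldol adduct | C=CCOc1ccc(cc1OC)[C@@H]2OC(=O)[C@@H]([C@H](O)c3ccc(OCC=C)c(OC)c3)[C@@H]2CO[Si](C)(C)C(C)(C)C | intermediate |
| 10 | Open-chain triol TBS ether | C=CCOc1ccc(cc1OC)[C@H](O)[C@@H](CO[Si](C)(C)C(C)(C)C)[C@@H](CO)[C@H](O)c2ccc(OCC=C)c(OC)c2 | intermediate |
| 11 | 2,3-cis-3,4-trans THF, TBS ether | C=CCOc1ccc(cc1OC)[C@@H]2OC[C@@H]([C@H](O)c3ccc(OCC=C)c(OC)c3)[C@@H]2CO[Si](C)(C)C(C)(C)C | intermediate |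
| 12 | THF diol | C=CCOc1ccc(cc1OC)[C@@H]2OC[C@@H]([C@H](O)c3ccc(OCC=C)c(OC)c3)[C@@H]2CO | intermediate |
| 13 | Bis-O-allyl lactol (trans-fused) | COc1cc([C@H]2O[C@@H](O)[C@H]3[C@H]2CO[C@H]3c2ccc(OCC=C)c(OC)c2)ccc1OCC=C | intermediate |
| 14 | (1R,3S,3aS,6R,6aS)-3,6-Bis(4-hydroxy-3-methoxyphenyl)hexahydrofuro[3,4-c]furan-1-ol | COc1cc([C@H]2O[C@@H](O)[C@H]3[C@H]2CO[C@H]3c2ccc(O)c(OC)c2)ccc1O | target |
| F1 | cis-4,5-Lactone imide with the (S)-auxiliary | C=CCOc1ccc(cc1OC)[C@@H]2OC(=O)C[C@@H]2C(=O)N3[C@@H](Cc4ccccc4)COC3=O | intermediate (fallback) |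

## Totals
Total steps: 11. Longest linear sequence: 11.

## Three steps most likely to fail
1. **Step 10 (trans-fused lactol).** The lactol may stay open as the hydroxy-aldehyde and epimerise at Cc, or DMP may also oxidise the benzylic Ca–OH. Fallback (different approach): mask Ca–OH as its TES ether before step 9, oxidise the freed primary alcohol under Swern conditions, then remove TES with buffered HF·pyridine in MeCN so ring closure occurs under non-oxidising conditions.
2. **Step 6 (lactone aldol).** The dr at Ca may be poor and the enolate may epimerise or undergo retro-aldol. Fallback (different approach): C-aroylate the enolate of 8 with methyl 4-allyloxy-3-methoxybenzoate, then set Ca and Cd by Ru-TsDPEN dynamic-kinetic transfer hydrogenation of the β-keto lactone (HCO2H/Et3N).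
3. **Step 2 (anti-aldol on the succinimide).** The selectivity with a CH2CO2Me α-substituent is unproven, and a wrong anti/syn ratio would give the trans-lactone. Fallback (different approach): run the Evans syn-aldol (Bu2BOTf, (S)-auxiliary), hydrolyse the methyl ester selectively (Me3SnOH), and close the lactone by Mitsunobu lactonisation, which inverts Ce to give cis-lactone F1, the (S)-auxiliary analogue of 6, which gives the same alcohol 7 in step 4.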